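**Remark on the chemistry.** The target, 5,6-dihydroxy-2-(4-hydroxy-2,5-dimethoxyphenyl)-7-methoxy-4H-chromen-4-one (C18H16O8), has no stereogenic element, and the C2–C1′ axis with a single ortho-methoxy group rotates freely. "Single enantiomer" is therefore taken to mean the one constitution given.

## The problem

The skeleton is an ordinary flavone; the difficulty lies in six oxygen substituents, three free and three methylated, with every free hydroxyl next to a methyl ether. On ring A, C5, C6, C7 and C8a all carry oxygen, and O5 and O6 must be free while O7 is methylated. The usual A-ring building blocks carry all three as OMe and leave a 6-OMe/7-OMe distinction to the end. On ring B the 4′-OH must be free beside the 5′-OMe, and no commodity 2,4,5-trioxygenated benzaldehyde has that oxygen differentiated. The heterocycle must close as the six-membered pyranone, not as the five-membered aurone. The 5,6-dihydroxy unit autoxidises in base, so it should be unveiled last and under acid.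

The feature that the plan exploits: O6 and the ring oxygen O1 (on C8a) are para to each other, and C5 and C7, the neighbours of C6, both carry oxygen. Ring A is therefore 2,6-dimethoxy-1,4-benzoquinone in its reduced form. C4a and C8 are its two symmetry-equivalent CH carbons, and the C4 carbonyl is an acyl group on one of them. Ring B has the same hidden symmetry: 2′-OMe and 5′-OMe are para, with C1′ and C4′ as the other para pair.

## Retrosynthesis

**13 ⇐ 12.** The O5–CH3 bond is cut last. This methyl ether is the only one peri to the C4 carbonyl and it also sits next to the free 6-OH, so chelation-controlled cleavage can single it out. Precursor 12 has its two other phenols (O6, O4′) already free, so no protecting group is left at the end.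

**12 ⇐ 10.** The O1–C2 bond is cut, which opens the pyranone to the o-hydroxyaryl ynone 10. The forward reaction is an isomerisation; run through the β-amino enone 11, it can only give the six-membered ring. The same amine removes the 4′-acetate.

**10 ⇐ 8 + 9 (key).** The C4–C4a bond is cut between the ynal 8 and the quinone 9. Cutting C2–C3 (aldol) or C2–C1′ (arylation) instead would leave a tetra-oxygenated A-ring ketone with differentiated oxygens still to be made. Cutting C4–C4a in the polar Friedel–Crafts sense would need an alkynoyl chloride and a Lewis acid on an electron-rich hydroquinone. In the radical sense the quinone itself is the acceptor and the aldehyde the acyl donor, two electrophilic carbons joined after polarity reversal by hydrogen-atom abstraction. The step needs no reagent and is redox-neutral. The quinone oxygen that ends as O6 is never alkylated, and the other becomes O1. Quinone 9 is a symmetric commodity, so the site of acylation is unambiguous.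

**8 ⇐ 7 ⇐ 5 + 6.** The C1′–C(sp) bond is cut (Sonogashira coupling of iodide 5 with propargyl alcohol 6), followed by adjustment of the alcohol to the aldehyde. The acetate on O4′ is chosen because it has no weak C–H bond for an excited quinone to abstract, it lowers the donor strength of ring B, and it falls off in the cyclisation step.

**5 ⇐ 4 ⇐ 1.** One C–I bond of the symmetric diiodide 1 is exchanged for C–O. The para relation of oxygen and iodine and the 2,5-dimethoxy pattern are fixed by the starting material, so no regiochemical question arises.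

## Roads not taken

**Alternative 1:** the obvious route. Cut C2–C3 and O1–C2: Claisen–Schmidt condensation of 1-(6-hydroxy-2,3,4-trimethoxyphenyl)ethanone A1 with 4-(benzyloxy)-2,5-dimethoxybenzaldehyde A2 gives chalcone A3. Oxidative cyclisation (iodine in DMSO) gives the 5,6,7-trimethoxyflavone A4, followed by demethylation at O5 and O6 and debenzylation. A4 carries five methyl ethers of which exactly two must go. The 6-OMe/7-OMe distinction rests on relay from a 5-O-metal chelate under excess aluminium halide, conditions that also threaten the 5′-OMe next to the liberated 4′-oxygen. A2 is not a commodity and needs its own steps, so nothing is saved. The chosen plan never methylates O6.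

**Alternative 2:** biomimetic late hydroxylation. Build the 6-deoxyflavone A5 and oxidise C6–H last, as the plant's flavone 6-hydroxylase does. Chemically, the 5-OH directs persulfate (Elbs) and other electrophilic oxidants to its para position C8, giving the 5,8-dihydroxy isomer A6. Correcting this by Wessely–Moser rearrangement needs hot hydriodic acid, which strips every methyl ether. Ortho-selective oxidants would first attack the more electron-rich B-ring phenol. The chosen plan brings O6 in with the quinone.

**Alternative 3:** three-component carbonylative Sonogashira annulation. Cut C4–C4a, C3–C4 and O1–C2: iodophenol A7, alkyne A8 and carbon monoxide under palladium give flavone A9. This is convergent, but A7 is a pentasubstituted benzene with four differentiated oxygens, so the real problem moves into a multi-step building block. Oxidative addition at its doubly ortho-substituted, electron-rich C–I bond is slow, aurone formation competes, and two benzyl groups must still be removed. The chosen plan makes the same C4–C4a bond from a C–H bond of a purchased quinone.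

Key step: step 5

## Route

**Step 1**
Reactants: 1 1,4-diiodo-2,5-dimethoxybenzene
Product: 4 4-iodo-2,5-dimethoxyphenol, via aryllithium 2 (not isolated), via dimethyl arylboronate 3 (not isolated)
Conditions: n-BuLi (1.0 equiv), THF, –78 °C; B(OMe)3, –78 → 0 °C; AcOH, 30% aq. H2O2, 0 °C → rt
Reagents that add atoms: n-butyllithium, [Li]CCCC (Li in 2 only); trimethyl borate, COB(OC)OC (B(OMe)2 in 3 only); hydrogen peroxide, OO (the phenol oxygen of 4)
Why: Iodine–lithium exchange on the symmetric diiodide should stop after one exchange, because the aryllithium deactivates the remaining C–I bond; borylation and oxidative 1,2-migration (boronate oxidation) then give the phenol with regiochemistry fixed by 1.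

**Step 2**
Reactants: 4 4-iodo-2,5-dimethoxyphenol
Product: 5 4-iodo-2,5-dimethoxyphenyl acetate
Conditions: Ac2O, Et3N, DMAP (cat.), CH2Cl2, 0 °C → rt
Reagents that add atoms: acetic anhydride, CC(=O)OC(C)=O
Why: Standard phenol acetylation; the acetate has no abstractable C–H bond for the photochemical step and is removed without an extra operation in step 6.

**Step 3**
Reactants: 5 4-iodo-2,5-dimethoxyphenyl acetate; 6 prop-2-yn-1-ol
Product: 7 4-(3-hydroxyprop-1-yn-1-yl)-2,5-dimethoxyphenyl acetate
Conditions: Pd(PPh3)2Cl2 (2 mol %), CuI (4 mol %), Et3N, THF, rt → 40 °C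
Reagents that add atoms: none
Why: Sonogashira coupling of an aryl iodide with a terminal alkyne; the aryl acetate and the free primary alcohol should tolerate triethylamine at this temperature.

**Step 4**
Reactants: 7 4-(3-hydroxyprop-1-yn-1-yl)-2,5-dimethoxyphenyl acetate
Product: 8 2,5-dimethoxy-4-(3-oxoprop-1-yn-1-yl)phenyl acetate
Conditions: activated MnO2 (10 equiv), CH2Cl2, rt
Reagents that add atoms: none
Why: MnO2 oxidation of a propargylic alcohol to the ynal; it is selective for activated alcohols and cannot over-oxidise to the acid, and the phenol is masked.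

**Step 5**
Reactants: 8 2,5-dimethoxy-4-(3-oxoprop-1-yn-1-yl)phenyl acetate; 9 2,6-dimethoxy-1,4-benzoquinone
Product: 10 4-[3-(3,6-dihydroxy-2,4-dimethoxyphenyl)-3-oxoprop-1-yn-1-yl]-2,5-dimethoxyphenyl acetate
Conditions: 9 (1 equiv), 8 (2 equiv, excess recoverable), degassed PhCF3/MeCN, blue LEDs (ca. 450 nm), 20–25 °C, Ar
Reagents that add atoms: none
Why: Proposed new method: light absorbed only by 9 gives its n,π* triplet, which should abstract the formyl hydrogen of 8, the weakest C–H bond present; the resulting σ-alkynoyl radical cannot lose CO (an alkynyl radical would result) and, being nucleophilic, should add to C3 of ground-state 9, the β-carbon of the C1 enone and one of two symmetry-equivalent CH carbons. This gives a radical stabilised by the adjacent methoxy and carbonyl groups; hydrogen return from the semiquinone (or chain transfer from 8) and enolisation then give the acylhydroquinone 10 with all atoms of both partners retained. The closest known reaction type is the photochemical Friedel–Crafts acylation of 1,4-quinones with aliphatic, aromatic and α,β-unsaturated aldehydes; new here are an alkynyl aldehyde and a doubly donor-substituted quinone. No ring is closed and no stereocentre is formed. C-acylation is needed over O-acylation, and radical addition at the ring carbon should secure it. Mono-acylation is needed; 10 is a hydroquinone, not an acceptor, and the corresponding acylquinone would be a stronger oxidant than 9, so 9 should not oxidise 10. Chemoselectivity over carbonyl–alkyne [2+2] photocycloaddition is needed; the alkyne is made electron-poor by the formyl group and the acetate tempers ring B. Energy transfer to the arylalkyne should be uphill, and there is no alkene to isomerise.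

**Step 6**
Reactants: 10 4-[3-(3,6-dihydroxy-2,4-dimethoxyphenyl)-3-oxoprop-1-yn-1-yl]-2,5-dimethoxyphenyl acetate
Product: 12 6-hydroxy-2-(4-hydroxy-2,5-dimethoxyphenyl)-5,7-dimethoxy-4H-chromen-4-one, via enaminone 11 (not isolated)
Conditions: Et2NH (10 equiv), degassed EtOH, rt then 70 °C, Ar; AcOH quench
Reagents that add atoms: diethylamine, CCNCC (its atoms are in 11 only; none remain in 12)
Why: Conjugate addition of the amine to the ynone gives the β-amino enone 11 (drawn E; the geometry is immaterial); the hydroxyl ortho to the ketone then adds to the β-carbon and expels the amine (6-endo-trig addition–elimination), so only the pyranone can form and never the aurone. Excess amine cleaves the aryl acetate by aminolysis; this is the known amine-mediated flavone synthesis from o-hydroxyaryl ynones.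

**Step 7**
Reactants: 12 6-hydroxy-2-(4-hydroxy-2,5-dimethoxyphenyl)-5,7-dimethoxy-4H-chromen-4-one
Product: 13 5,6-dihydroxy-2-(4-hydroxy-2,5-dimethoxyphenyl)-7-methoxy-4H-chromen-4-one
Conditions: BCl3 (1 M in CH2Cl2, 4 equiv), CH2Cl2, –78 → 0 °C; then MeOH, aq. HCl, rt
Reagents that add atoms: none
Why: Chelation-controlled demethylation: boron bound between the C4 carbonyl and the peri 5-OMe (six-membered chelate) lets chloride cleave only that O–CH3 bond. Once O5 is free, O5 and O6 should be tied up as a cyclic chloroborate, which lowers the Lewis acidity near the 7-OMe; the B-ring methyl ethers have no carbonyl to chelate.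

## Compound list

1 | 1,4-diiodo-2,5-dimethoxybenzene | COc1cc(I)c(OC)cc1I | starting material
2 | (4-iodo-2,5-dimethoxyphenyl)lithium | [Li]c1cc(OC)c(I)cc1OC | intermediate (not isolated)
3 | dimethyl (4-iodo-2,5-dimethoxyphenyl)boronate | COB(OC)c1cc(OC)c(I)cc1OC | intermediate (not isolated)
4 | 4-iodo-2,5-dimethoxyphenol | COc1cc(O)c(OC)cc1I | intermediate
5 | 4-iodo-2,5-dimethoxyphenyl acetate | COc1cc(OC(C)=O)c(OC)cc1I | intermediate
6 | prop-2-yn-1-ol | C#CCO | starting material
7 | 4-(3-hydroxyprop-1-yn-1-yl)-2,5-dimethoxyphenyl acetate | COc1cc(OC(C)=O)c(OC)cc1C#CCO | intermediate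
8 | 2,5-dimethoxy-4-(3-oxoprop-1-yn-1-yl)phenyl acetate | COc1cc(OC(C)=O)c(OC)cc1C#CC=O | intermediate
9 | 2,6-dimethoxy-1,4-benzoquinone | COC1=CC(=O)C=C(OC)C1=O | starting material
10 | 4-[3-(3,6-dihydroxy-2,4-dimethoxyphenyl)-3-oxoprop-1-yn-1-yl]-2,5-dimethoxyphenyl acetate | COc1cc(O)c(C(=O)C#Cc2cc(OC)c(OC(C)=O)cc2OC)c(OC)c1O | intermediate
11 | 4-[(E)-1-(diethylamino)-3-(3,6-dihydroxy-2,4-dimethoxyphenyl)-3-oxoprop-1-en-1-yl]-2,5-dimethoxyphenyl acetate | CCN(CC)/C(=C/C(=O)c1c(O)cc(OC)c(O)c1OC)c1cc(OC)c(OC(C)=O)cc1OC | intermediate (not isolated)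
12 | 6-hydroxy-2-(4-hydroxy-2,5-dimethoxyphenyl)-5,7-dimethoxy-4H-chromen-4-one | COc1cc2oc(-c3cc(OC)c(O)cc3OC)cc(=O)c2c(OC)c1O | intermediate
13 | 5,6-dihydroxy-2-(4-hydroxy-2,5-dimethoxyphenyl)-7-methoxy-4H-chromen-4-one | COc1cc(-c2cc(=O)c3c(O)c(O)c(OC)cc3o2)c(OC)cc1O | target

## Step count and risk

Total steps: 7. Longest linear sequence: 7 (1 → 13); 6 and 9 enter as purchased.

**Step 5 (key step, Proposed new method).** The likely failure is unproductive decay of the excited quinone. Possible channels are electron transfer from the electron-rich aryl alkyne followed by back transfer, hydrogen abstraction from the product hydroquinone, carbonyl–alkyne photocycloaddition, and acylation at oxygen. The fallback makes the same C4–C4a bond by known polar chemistry; it sets out from 9 and 8 and comes back at 12. Reduction of 9 (aq. Na2S2O4) gives 2,6-dimethoxybenzene-1,4-diol F1. MOMCl/i-Pr2NEt gives 1,3-dimethoxy-2,5-bis(methoxymethoxy)benzene F2. Directed ortho-lithiation (n-BuLi, TMEDA, THF, 0 °C) at the CH flanked by OMe and OMOM gives [2,4-dimethoxy-3,6-bis(methoxymethoxy)phenyl]lithium F3. Addition of F3 to the aldehyde of 8 at –78 °C gives the racemic propargylic alcohol 4-{3-[2,4-dimethoxy-3,6-bis(methoxymethoxy)phenyl]-3-hydroxyprop-1-yn-1-yl}-2,5-dimethoxyphenyl acetate F4. MnO2 gives the ynone 4-{3-[2,4-dimethoxy-3,6-bis(methoxymethoxy)phenyl]-3-oxoprop-1-yn-1-yl}-2,5-dimethoxyphenyl acetate F5. Et2NH/EtOH adds to the ynone and removes the acetate, giving the enaminone (E)-3-(diethylamino)-1-[2,4-dimethoxy-3,6-bis(methoxymethoxy)phenyl]-3-(4-hydroxy-2,5-dimethoxyphenyl)prop-2-en-1-one F6. Any acetate lost at the lithium stage converges here. HCl/MeOH at 60 °C then removes both MOM groups and closes the pyranone to 12.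

**Step 6.** Autoxidation of the hydroquinone under basic amine, or incomplete expulsion of the amine and incomplete acetate aminolysis, may erode the step. The fallback sets out from 10, comes back at 12, and changes the activation from nucleophilic to electrophilic. TfOH in CH2Cl2 (0 °C → rt) promotes 6-endo cyclisation of the o-alkynoylphenol to 4-(6-hydroxy-5,7-dimethoxy-4-oxo-4H-chromen-2-yl)-2,5-dimethoxyphenyl acetate F7. The acetate is then removed separately by acid methanolysis (HCl/MeOH, 50 °C).

**Step 7.** Over-demethylation at O7 or O5′, assisted by the neighbouring boron phenoxides, or incomplete reaction of a poorly soluble polyphenol, is the risk. The fallback sets out from 12, comes back at 13, and removes the neighbouring-group effect by masking. Ac2O/pyridine gives the diacetate 4-[6-(acetyloxy)-5,7-dimethoxy-4-oxo-4H-chromen-2-yl]-2,5-dimethoxyphenyl acetate F8. BCl3 then cleaves only the peri methyl ether to give 4-[6-(acetyloxy)-5-hydroxy-7-methoxy-4-oxo-4H-chromen-2-yl]-2,5-dimethoxyphenyl acetate F9. HCl/MeOH removes both acetates under acid.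

**Step 1.** Double exchange or premature protonation would give mixtures of diiodide, monoiodide and diol precursors. The fallback sets out from 1, comes back at 4, and replaces the organolithium sequence with a copper-catalysed C–O coupling. It uses CuI, 1,10-phenanthroline, KOH and aqueous DMSO at 100 °C, with 1 in excess. The first phenoxide formed deactivates the remaining C–I bond, which should favour mono-hydroxylation. No new compound is made.

## Further compounds

F1 | step 5 | 2,6-dimethoxybenzene-1,4-diol | COc1cc(O)cc(OC)c1O
F2 | step 5 | 1,3-dimethoxy-2,5-bis(methoxymethoxy)benzene | COCOc1cc(OC)c(OCOC)c(OC)c1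
F3 | step 5 | [2,4-dimethoxy-3,6-bis(methoxymethoxy)phenyl]lithium | [Li]c1c(OCOC)cc(OC)c(OCOC)c1OC
F4 | step 5 | 4-{3-[2,4-dimethoxy-3,6-bis(methoxymethoxy)phenyl]-3-hydroxyprop-1-yn-1-yl}-2,5-dimethoxyphenyl acetate (racemic) | COCOc1cc(OC)c(OCOC)c(OC)c1C(O)C#Cc1cc(OC)c(OC(C)=O)cc1OC
F5 | step 5 | 4-{3-[2,4-dimethoxy-3,6-bis(methoxymethoxy)phenyl]-3-oxoprop-1-yn-1-yl}-2,5-dimethoxyphenyl acetate | COCOc1cc(OC)c(OCOC)c(OC)c1C(=O)C#Cc1cc(OC)c(OC(C)=O)cc1OC
F6 | step 5 | (E)-3-(diethylamino)-1-[2,4-dimethoxy-3,6-bis(methoxymethoxy)phenyl]-3-(4-hydroxy-2,5-dimethoxyphenyl)prop-2-en-1-one | CCN(CC)/C(=C/C(=O)c1c(OCOC)cc(OC)c(OCOC)c1OC)c1cc(OC)c(O)cc1OC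
F7 | step 6 | 4-(6-hydroxy-5,7-dimethoxy-4-oxo-4H-chromen-2-yl)-2,5-dimethoxyphenyl acetate | COc1cc2oc(-c3cc(OC)c(OC(C)=O)cc3OC)cc(=O)c2c(OC)c1O
F8 | step 7 | 4-[6-(acetyloxy)-5,7-dimethoxy-4-oxo-4H-chromen-2-yl]-2,5-dimethoxyphenyl acetate | COc1cc2oc(-c3cc(OC)c(OC(C)=O)cc3OC)cc(=O)c2c(OC)c1OC(C)=O
F9 | step 7 | 4-[6-(acetyloxy)-5-hydroxy-7-methoxy-4-oxo-4H-chromen-2-yl]-2,5-dimethoxyphenyl acetate | COc1cc2oc(-c3cc(OC)c(OC(C)=O)cc3OC)cc(=O)c2c(O)c1OC(C)=O
F0 | step 1 | none | none
A1 | alternative 1 | 1-(6-hydroxy-2,3,4-trimethoxyphenyl)ethan-1-one | CC(=O)c1c(O)cc(OC)c(OC)c1OC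
A2 | alternative 1 | 4-(benzyloxy)-2,5-dimethoxybenzaldehyde | COc1cc(OCc2ccccc2)c(OC)cc1C=O
A3 | alternative 1 | (E)-3-[4-(benzyloxy)-2,5-dimethoxyphenyl]-1-(6-hydroxy-2,3,4-trimethoxyphenyl)prop-2-en-1-one | COc1cc(OCc2ccccc2)c(OC)cc1/C=C/C(=O)c1c(O)cc(OC)c(OC)c1OC
A4 | alternative 1 | 2-[4-(benzyloxy)-2,5-dimethoxyphenyl]-5,6,7-trimethoxy-4H-chromen-4-one | COc1cc2oc(-c3cc(OC)c(OCc4ccccc4)cc3OC)cc(=O)c2c(OC)c1OC
A5 | alternative 2 | 5-hydroxy-2-(4-hydroxy-2,5-dimethoxyphenyl)-7-methoxy-4H-chromen-4-one | COc1cc(O)c2c(c1)oc(-c1cc(OC)c(O)cc1OC)cc2=O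
A6 | alternative 2 | 5,8-dihydroxy-2-(4-hydroxy-2,5-dimethoxyphenyl)-7-methoxy-4H-chromen-4-one | COc1cc(O)c2c(c1O)oc(-c1cc(OC)c(O)cc1OC)cc2=O
A7 | alternative 3 | 4-(benzyloxy)-2-iodo-3,5-dimethoxyphenol | COc1cc(O)c(I)c(OC)c1OCc1ccccc1
A8 | alternative 3 | 1-(benzyloxy)-4-ethynyl-2,5-dimethoxybenzene | C#Cc1cc(OC)c(OCc2ccccc2)cc1OC
A9 | alternative 3 | 6-(benzyloxy)-2-[4-(benzyloxy)-2,5-dimethoxyphenyl]-5,7-dimethoxy-4H-chromen-4-one | COc1cc2oc(-c3cc(OC)c(OCc4ccccc4)cc3OC)cc(=O)c2c(OC)c1OCc1ccccc1
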